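**Plan**

- Retrosynthetic cuts: (i) the C8–O aryl ether, made by Mitsunobu inversion at C8 between an 8-epi alcohol of the tetrahydrochromone and 6-hydroxy-7-methoxy-2-(2-phenylethyl)chromone; (ii) O1–C8a and C4–C4a of the tetrahydrochromone pyranone (acylketene plus enol ether); (iii) C4a=C8a, made by loss of SO2 from a thiepane 1,1-dioxide.
- Feature used: the enol-ether double bond C4a=C8a closes a carbocycle whose other four atoms, C5–C8, are a row of carbinol carbons, i.e. C2–C5 of a hexitol. Bridging the chain ends C1 (C4a) and C6 (C8a) by sulfur gives a seven-membered ring that can contract onto exactly this bond.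
- Forward order: 3,4-O-isopropylidene-D-mannitol → L-ido bis-epoxide → C2-symmetric thiepane → S,O-acetal with a methylene tether O8–CH2–O–C8a → sulfone → Ramberg–Bäcklund contraction to the cyclohexene enol ether → pyranone annulation (tether lost as formaldehyde, 8-OH freed) → Mitsunobu union with the aromatic chromone (four separate steps) → acid deprotection.
- Stereochemistry: C6 and C7 are C3 and C4 of D-mannitol; C5 is mannitol C2, inverted in the epoxide closure; C8 is mannitol C5, inverted in the epoxide closure and again in the Mitsunobu step. No stereocentre is set by a reagent.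

Key step: step 8

Remark: chromone numbering (O1, C2–C4, C4a, C5–C8, C8a) is used for the carbocycle throughout; hexitol C1–C6 become C4a, C5, C6, C7, C8, C8a.
Remark: the acetal carbon of 9 and 10 and the new sp3 centres of the transient species 11, 12 and 18 are drawn as one diastereomer each (cis ring fusions); all of them become sp2 later, so their configuration is without consequence.

**Route**

Step 1
Reactants: 1 3,4-O-isopropylidene-D-mannitol
Product: 2 1,6-di-O-benzoyl-3,4-O-isopropylidene-D-mannitol
Conditions: BzCl (2.05 equiv), pyridine, CH2Cl2, −30 °C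
Reagents that add atoms: benzoyl chloride, O=C(Cl)c1ccccc1
Why: Selective esterification, since acyl transfer to the two primary hydroxyls is much faster than to the hindered secondary ones at low temperature; no stereocentre is touched.

Step 2
Reactants: 2 1,6-di-O-benzoyl-3,4-O-isopropylidene-D-mannitol
Product: 3 1,6-di-O-benzoyl-3,4-O-isopropylidene-2,5-di-O-mesyl-D-mannitol
Conditions: MsCl, Et3N, CH2Cl2, 0 °C
Reagents that add atoms: methanesulfonyl chloride, CS(=O)(=O)Cl
Why: Standard sulfonylation of the two remaining secondary hydroxyls with retention, which installs the leaving groups for the epoxide closure.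

Step 3
Reactants: 3 1,6-di-O-benzoyl-3,4-O-isopropylidene-2,5-di-O-mesyl-D-mannitol
Product: 5 1,2:5,6-dianhydro-3,4-O-isopropylidene-L-iditol, via diol dimesylate 4 (not isolated)
Conditions: K2CO3, MeOH, rt
Reagents that add atoms: none
Why: Methanolysis of the benzoates frees the primary alkoxides, which displace the neighbouring mesylates by intramolecular Williamson closure (3-exo-tet SN2), so that C2 and C5 are inverted and the D-manno chain becomes the C2-symmetric L-ido bis-epoxide.

Step 4
Reactants: 5 1,2:5,6-dianhydro-3,4-O-isopropylidene-L-iditol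
Product: 6 1,6-dideoxy-1,6-epithio-3,4-O-isopropylidene-L-iditol
Conditions: Na2S·9H2O, EtOH, reflux
Reagents that add atoms: sodium sulfide, [Na+].[Na+].[S-2]
Why: Double SN2 epoxide opening, known for this class of bis-epoxides: sulfide opens one epoxide at its primary carbon and the thiolate opens the second one at the primary carbon too (7-endo-tet, preferred over 6-exo attack at the secondary carbon next to the trans-dioxolane), so the thiepane forms and no stereocentre is touched.

Step 5
Reactants: 6 1,6-dideoxy-1,6-epithio-3,4-O-isopropylidene-L-iditol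
Product: 7 1,6-dideoxy-1,6-epithio-3,4-O-isopropylidene-2,5-bis-O-(methoxymethyl)-L-iditol
Conditions: MOMCl, iPr2NEt, Bu4NI (cat.), CH2Cl2, 0 → 40 °C
Reagents that add atoms: chloromethyl methyl ether, COCCl
Why: Williamson-type O-alkylation (MOM protection) of the two homotopic hydroxyls; the groups are base-stable, and the one next to the future acetal carbon serves as internal nucleophile in step 6.

Step 6
Reactants: 7 1,6-dideoxy-1,6-epithio-3,4-O-isopropylidene-2,5-bis-O-(methoxymethyl)-L-iditol
Product: 9 3,4-O-isopropylidene-5-O-(methoxymethyl)-1,2-O-methylene-6-thio-L-idoseptanose, via thionium chloride 8 (not isolated)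
Conditions: NCS (1.0 equiv), K2CO3 (solid), CH2Cl2, 0 °C → rt
Reagents that add atoms: none
Why: Proposed new method: NCS should convert the sulfide into a chlorosulfonium ion and then into the thionium ion 8 (Pummerer-type α-chlorination pathway); the methoxy oxygen of the MOM group on the adjacent carbon is expected to add to it (5-exo) instead of chloride, and the oxonium ion then loses its methyl group to chloride as MeCl, which makes the closure irreversible and gives the cis-fused cyclic formal; C2 symmetry makes the two α-carbons equivalent, so no regiochemical question arises; the closest known reaction types are the NCS chlorination of sulfides to α-chloro sulfides and the capture of oxocarbenium, halonium or epoxonium ions by a neighbouring MOM ether to give a cyclic formal.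

Step 7
Reactants: 9 3,4-O-isopropylidene-5-O-(methoxymethyl)-1,2-O-methylene-6-thio-L-idoseptanose
Product: 10 3,4-O-isopropylidene-5-O-(methoxymethyl)-1,2-O-methylene-6-thio-L-idoseptanose S,S-dioxide
Conditions: mCPBA (2.2 equiv), NaHCO3, CH2Cl2, 0 °C → rt
Reagents that add atoms: mCPBA, OOC(=O)c1cccc(Cl)c1
Why: Peracid oxidation of the sulfide through the sulfoxide to the sulfone, as in the preparation of glycosyl sulfones; the buffer protects the acetals.

Step 8
Reactants: 10 3,4-O-isopropylidene-5-O-(methoxymethyl)-1,2-O-methylene-6-thio-L-idoseptanose S,S-dioxide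
Product: 13 4,5-O-isopropylidene-3-O-(methoxymethyl)-1,6-O-methylenecyclohex-1-ene-1,3,4,5,6-pentol (all-trans at C3–C6; L-ido), via α-bromo sulfone 11 (not isolated), via episulfone 12 (not isolated)
Conditions: BrCF2CF2Br, KOH/Al2O3, t-BuOH–CH2Cl2, 0 °C → rt
Reagents that add atoms: none
Why: Halogenative Ramberg–Bäcklund reaction (Meyers–Chan type): KOH on alumina deprotonates the CH2 group α to the sulfone, BrCF2CF2Br transfers Br+ to give 11, the carbanion at the acetal α'-carbon displaces bromide in a 1,3-elimination to the episulfone 12, and cheletropic loss of SO2 forms the C4a=C8a bond, so the seven-membered thiepane contracts to the six-membered carbocycle. The closest known reactions are the Ramberg–Bäcklund contraction of hexitol-derived thiepane S,S-dioxides to conduritol derivatives and the same reaction of glycosyl sulfones, which gives enol ethers. The only ring closed is the transient thiirane dioxide (3-exo-tet); the cyclohexene is the contracted thiepane, and its double bond can only be Z. No stereocentre is created: C5–C8 are spectators and the acetal centre becomes sp2. The step needs the 1,3-elimination to outrun β-elimination of an alkoxide from either α-sulfonyl carbanion; on the acetal side the β-oxygen is tied back in the dioxolane, whose C–O bond is held out of line with the carbanion orbital, and on the CH2 side the carbanion is brominated as fast as it forms. The bromine source fragments to tetrafluoroethene and bromide and not to a carbene, so the electron-rich enol ether 13 should survive.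

Step 9
Reactants: 14 2,2,6-trimethyl-4H-1,3-dioxin-4-one; 15 benzyl bromide
Product: 16 2,2-dimethyl-6-(2-phenylethyl)-4H-1,3-dioxin-4-one
Conditions: LDA, THF–DMPU, −78 °C; then 15, −78 → −20 °C
Reagents that add atoms: none
Why: γ-Alkylation of the lithium dienolate of the dioxinone (vinylogous enolate alkylation), which is known to take place at the exocyclic 6-methyl carbon with reactive halides.

Step 10
Reactants: 13 4,5-O-isopropylidene-3-O-(methoxymethyl)-1,6-O-methylenecyclohex-1-ene-1,3,4,5,6-pentol; 16 2,2-dimethyl-6-(2-phenylethyl)-4H-1,3-dioxin-4-one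
Product: 20 (5S,6R,7R,8R)-8-hydroxy-6,7-(isopropylidenedioxy)-5-(methoxymethoxy)-2-(2-phenylethyl)-5,6,7,8-tetrahydro-4H-chromen-4-one, via acylketene 17 (not isolated), via cycloadduct 18 (not isolated), via hemiformal 19 (not isolated)
Conditions: 16 (2.5 equiv, slow addition), toluene, 110 °C; after 16 is consumed, cool to rt, PPTS (0.2 equiv)
Reagents that add atoms: none
Why: Thermal retro-[4+2] of the dioxinone releases the acylketene 17, which adds to the electron-rich enol ether in a hetero-Diels–Alder reaction (C4a to the ketene carbon, the acyl oxygen to C8a), and acid-catalysed β-elimination of the acetal oxygen from C8a of 18 gives the γ-pyrone, while the hemiformal 19 left on O8 loses formaldehyde so that only the 8-hydroxyl is set free; the sp3 centres of 18 are lost again and C5–C8 are untouched.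

Step 11
Reactants: 21 2-methoxybenzene-1,4-diol
Product: 22 1-(2,5-dihydroxy-4-methoxyphenyl)ethanone
Conditions: AcOH, BF3·OEt2, 90 °C; then aq. NaOAc
Reagents that add atoms: acetic acid, CC(=O)O
Why: Boron trifluoride-promoted Friedel–Crafts (Nencki-type) acylation at the only position that is para to the methoxy group and ortho to a hydroxyl.

Step 12
Reactants: 22 1-(2,5-dihydroxy-4-methoxyphenyl)ethanone; 15 benzyl bromide
Product: 23 1-[5-(benzyloxy)-2-hydroxy-4-methoxyphenyl]ethanone
Conditions: K2CO3 (1.1 equiv), acetone, 50 °C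
Reagents that add atoms: none
Why: Williamson benzylation under weak base spares the 2-hydroxyl, which is hydrogen-bonded to the acetyl group and much less nucleophilic.

Step 13
Reactants: 23 1-[5-(benzyloxy)-2-hydroxy-4-methoxyphenyl]ethanone; 24 ethyl 3-phenylpropanoate
Product: 26 6-(benzyloxy)-7-methoxy-2-(2-phenylethyl)-4H-chromen-4-one, via diketone 25 (not isolated)
Conditions: NaH (3.5 equiv), THF, reflux; aq. HCl quench; then TsOH·H2O (cat.), toluene, 80 °C
Reagents that add atoms: none
Why: Claisen condensation of the ketone enolate (as the phenoxide dianion) with the ester gives the 1,3-diketone 25, and acid-catalysed cyclodehydration (phenol oxygen onto the distal carbonyl, then loss of water) closes the chromone.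

Step 14
Reactants: 26 6-(benzyloxy)-7-methoxy-2-(2-phenylethyl)-4H-chromen-4-one
Product: 27 6-hydroxy-7-methoxy-2-(2-phenylethyl)-4H-chromen-4-one
Conditions: H2 (1 atm), 10% Pd/C, EtOAc–MeOH, rt
Reagents that add atoms: none
Why: Hydrogenolysis of the benzyl aryl ether over palladium is much faster than reduction of the chromone C2=C3 bond, which is a vinylogous ester.

Step 15
Reactants: 20 (5S,6R,7R,8R)-8-hydroxy-6,7-(isopropylidenedioxy)-5-(methoxymethoxy)-2-(2-phenylethyl)-5,6,7,8-tetrahydro-4H-chromen-4-one; 27 6-hydroxy-7-methoxy-2-(2-phenylethyl)-4H-chromen-4-one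
Product: 28 (5S,6R,7S,8S)-6,7-(isopropylidenedioxy)-5-(methoxymethoxy)-8-{[7-methoxy-4-oxo-2-(2-phenylethyl)-4H-chromen-6-yl]oxy}-2-(2-phenylethyl)-5,6,7,8-tetrahydro-4H-chromen-4-one
Conditions: PPh3, DIAD, THF, 0 °C → rt
Reagents that add atoms: none
Why: Mitsunobu etherification, in which the alkoxyphosphonium salt at C8 is displaced by the phenoxide of 27 with SN2 inversion, so the 7,8-trans alcohol becomes the 7,8-cis aryl ether (8S); C8 is next to the electron-poor C8a of the pyrone, which favours SN2 over ionisation, and the equatorial leaving group has no antiperiplanar hydrogen for E2.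

Step 16
Reactants: 28 (5S,6R,7S,8S)-6,7-(isopropylidenedioxy)-5-(methoxymethoxy)-8-{[7-methoxy-4-oxo-2-(2-phenylethyl)-4H-chromen-6-yl]oxy}-2-(2-phenylethyl)-5,6,7,8-tetrahydro-4H-chromen-4-one
Product: 29 (5S,6R,7S,8S)-5,6,7-trihydroxy-8-{[7-methoxy-4-oxo-2-(2-phenylethyl)-4H-chromen-6-yl]oxy}-2-(2-phenylethyl)-5,6,7,8-tetrahydro-4H-chromen-4-one
Conditions: 3 M aq. HCl–THF (1:3), 40 °C
Reagents that add atoms: none
Why: Acid hydrolysis of the MOM acetal and of the strained trans-fused acetonide cleaves only O–C–O bonds, so the C–O bonds at C5, C6 and C7, the aryl ether and all four stereocentres should stay intact.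

**Compound list**

1 | 3,4-O-isopropylidene-D-mannitol | OC[C@@H](O)[C@H]1OC(C)(C)O[C@@H]1[C@H](O)CO | starting material
2 | 1,6-di-O-benzoyl-3,4-O-isopropylidene-D-mannitol | O=C(OC[C@@H](O)[C@H]1OC(C)(C)O[C@@H]1[C@H](O)COC(=O)c1ccccc1)c1ccccc1 | intermediate
3 | 1,6-di-O-benzoyl-3,4-O-isopropylidene-2,5-di-O-mesyl-D-mannitol | O=C(OC[C@@H](OS(C)(=O)=O)[C@H]1OC(C)(C)O[C@@H]1[C@H](OS(C)(=O)=O)COC(=O)c1ccccc1)c1ccccc1 | intermediate
4 | 3,4-O-isopropylidene-2,5-di-O-mesyl-D-mannitol (diol dimesylate, not isolated) | OC[C@@H](OS(C)(=O)=O)[C@H]1OC(C)(C)O[C@@H]1[C@H](OS(C)(=O)=O)CO | intermediate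
5 | 1,2:5,6-dianhydro-3,4-O-isopropylidene-L-iditol | C1O[C@@H]1[C@H]1OC(C)(C)O[C@@H]1[C@@H]1CO1 | intermediate
6 | 1,6-dideoxy-1,6-epithio-3,4-O-isopropylidene-L-iditol (C2-symmetric thiepane-3,6-diol, 4,5-acetonide) | S1C[C@H](O)[C@H]2OC(C)(C)O[C@@H]2[C@@H](O)C1 | intermediate
7 | 1,6-dideoxy-1,6-epithio-3,4-O-isopropylidene-2,5-bis-O-(methoxymethyl)-L-iditol | S1C[C@H](OCOC)[C@H]2OC(C)(C)O[C@@H]2[C@@H](OCOC)C1 | intermediate
8 | thionium chloride of 7 (S=C at one α-carbon, not isolated) | [Cl-].[S+]1C[C@H](OCOC)[C@H]2OC(C)(C)O[C@@H]2[C@@H](OCOC)C=1 | intermediate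
9 | 3,4-O-isopropylidene-5-O-(methoxymethyl)-1,2-O-methylene-6-thio-L-idoseptanose (ring sulfur, 1,2-cis dioxolane) | S1C[C@H](OCOC)[C@H]2OC(C)(C)O[C@@H]2[C@H]3OCO[C@@H]13 | intermediate
10 | S,S-dioxide of 9 | O=S1(=O)C[C@H](OCOC)[C@H]2OC(C)(C)O[C@@H]2[C@H]3OCO[C@@H]13 | intermediate
11 | α-bromo sulfone (Br on the CH2 α-carbon of 10, not isolated) | O=S1(=O)[C@H](Br)[C@H](OCOC)[C@H]2OC(C)(C)O[C@@H]2[C@H]3OCO[C@@H]13 | intermediate
12 | episulfone (thiirane 1,1-dioxide fused to the new cyclohexane, not isolated) | O=S1(=O)[C@@H]2[C@H](OCOC)[C@H]3OC(C)(C)O[C@@H]3[C@H]4OCO[C@@]124 | intermediate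
13 | 4,5-O-isopropylidene-3-O-(methoxymethyl)-1,6-O-methylenecyclohex-1-ene-1,3,4,5,6-pentol (C1=C2 is the future C8a=C4a; all-trans at C3–C6, L-ido) | C1=C3OCO[C@@H]3[C@H]2OC(C)(C)O[C@@H]2[C@H]1OCOC | intermediate
14 | 2,2,6-trimethyl-4H-1,3-dioxin-4-one | CC1=CC(=O)OC(C)(C)O1 | starting material
15 | benzyl bromide | BrCc1ccccc1 | starting material
16 | 2,2-dimethyl-6-(2-phenylethyl)-4H-1,3-dioxin-4-one | CC1(C)OC(=O)C=C(CCc2ccccc2)O1 | intermediate
17 | 3-oxo-5-phenylpent-1-en-1-one (acylketene, not isolated) | O=C=CC(=O)CCc1ccccc1 | intermediate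
18 | hetero-Diels–Alder adduct (2,3-dihydro-4-pyranone with C8a as ketal carbon and C4a–H, not isolated) | O=C1C=C(CCc2ccccc2)O[C@@]23OCO[C@@H]2[C@H]2OC(C)(C)O[C@@H]2[C@@H](OCOC)[C@@H]13 | intermediate
19 | 8-O-(hydroxymethyl) hemiformal of 20 (not isolated) | O=c1cc(CCc2ccccc2)oc2c1[C@H](OCOC)[C@H]1OC(C)(C)O[C@@H]1[C@H]2OCO | intermediate
20 | (5S,6R,7R,8R)-8-hydroxy-6,7-(isopropylidenedioxy)-5-(methoxymethoxy)-2-(2-phenylethyl)-5,6,7,8-tetrahydro-4H-chromen-4-one | O=c1cc(CCc2ccccc2)oc2c1[C@H](OCOC)[C@H]1OC(C)(C)O[C@@H]1[C@H]2O | intermediate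
21 | 2-methoxybenzene-1,4-diol (methoxyhydroquinone) | COc1cc(O)ccc1O | starting material
22 | 1-(2,5-dihydroxy-4-methoxyphenyl)ethanone | CC(=O)c1cc(O)c(OC)cc1O | intermediate
23 | 1-[5-(benzyloxy)-2-hydroxy-4-methoxyphenyl]ethanone | CC(=O)c1cc(OCc2ccccc2)c(OC)cc1O | intermediate
24 | ethyl 3-phenylpropanoate | CCOC(=O)CCc1ccccc1 | starting material
25 | 1-[5-(benzyloxy)-2-hydroxy-4-methoxyphenyl]-5-phenylpentane-1,3-dione (not isolated) | O=C(CC(=O)CCc1ccccc1)c1cc(OCc2ccccc2)c(OC)cc1O | intermediate
26 | 6-(benzyloxy)-7-methoxy-2-(2-phenylethyl)-4H-chromen-4-one | COc1cc2oc(CCc3ccccc3)cc(=O)c2cc1OCc1ccccc1 | intermediate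
27 | 6-hydroxy-7-methoxy-2-(2-phenylethyl)-4H-chromen-4-one | COc1cc2oc(CCc3ccccc3)cc(=O)c2cc1O | intermediate
28 | (5S,6R,7S,8S)-6,7-(isopropylidenedioxy)-5-(methoxymethoxy)-8-{[7-methoxy-4-oxo-2-(2-phenylethyl)-4H-chromen-6-yl]oxy}-2-(2-phenylethyl)-5,6,7,8-tetrahydro-4H-chromen-4-one | O=c1cc(CCc2ccccc2)oc2c1[C@H](OCOC)[C@H]1OC(C)(C)O[C@@H]1[C@@H]2Oc1cc2c(=O)cc(CCc3ccccc3)oc2cc1OC | intermediate
29 | (5S,6R,7S,8S)-5,6,7-trihydroxy-8-{[7-methoxy-4-oxo-2-(2-phenylethyl)-4H-chromen-6-yl]oxy}-2-(2-phenylethyl)-5,6,7,8-tetrahydro-4H-chromen-4-one | COc1cc2oc(CCc3ccccc3)cc(=O)c2cc1O[C@@H]1c2oc(CCc3ccccc3)cc(=O)c2[C@H](O)[C@@H](O)[C@@H]1O | target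

**Count**

Total steps: 16. Longest linear sequence: 11 steps (steps 1–8, 10, 15, 16) from 3,4-O-isopropylidene-D-mannitol.

**Steps most likely to fail**

1. Step 6 (proposed new method). The thionium ion may be taken by chloride, lose a proton to a vinyl sulfide, or be chlorinated a second time at the other α-carbon before the MOM oxygen closes and is demethylated.
Fallback with known chemistry, setting out from 6 and coming back at 20: both hydroxyls of 6 are acetylated (Ac2O, pyridine) to the diacetate F1. NCS chlorination α to sulfur, followed by MeOH and 2,6-lutidine, lets the neighbouring acetate capture the thionium ion as an acetoxonium ion, which methanol closes to the cyclic methyl orthoacetate F2 (classical 1,2-orthoester formation; C2 symmetry again removes the regiochemical question). The remote acetate is removed with NaOMe in MeOH to give the orthoester alcohol F3, which is capped with MOMCl and iPr2NEt as the orthoester MOM ether F4. Buffered mCPBA gives the orthoester sulfone F5, and the Ramberg–Bäcklund conditions of step 8 contract it to the orthoester-bridged enol ether F6. Annulation with 16 as in step 10 expels the orthoester oxygen from C8a, and the hemi-orthoester collapses to the 8-O-acetyl pyranone F7, which K2CO3 in MeOH at 0 °C converts into 20.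

2. Step 8 (key step). The carbanion at the CH2 α-carbon may expel the neighbouring methoxymethoxide (β-elimination to a vinyl sulfone) faster than it is brominated, or halogenation and closure may be slow at the hindered acetal carbon.
Fallback, setting out from 10 and coming back at 13: the two events are separated into a classical two-stage Ramberg–Bäcklund sequence. The CH2 carbanion is generated alone under kinetic control (LiHMDS, THF, −78 °C) and quenched at once with hexachloroethane to give the isolated α-chloro sulfone F8. Then t-BuOK in THF (−78 → 0 °C) only has to deprotonate the acetal carbon, whose carbanion is held back from β-elimination by the dioxolane, and the 1,3-elimination and loss of SO2 give 13.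

3. Step 15. Formation of the alkoxyphosphonium salt at the hindered C8 carbinol next to the trans-acetonide may be slow, so that alkylation of the hydrazide or partial loss of inversion competes with ether formation.
Fallback, setting out from 20 and coming back at 28: the alcohol is activated separately as the 8-O-triflate F9 (Tf2O, 2,6-di-tert-butylpyridine, CH2Cl2, −40 °C) and displaced with the preformed caesium phenoxide of 27 (Cs2CO3, MeCN, 0 °C), an SN2 reaction with the same inversion at C8.

**Further compounds**

F1 | step 6 | 2,5-di-O-acetyl-1,6-dideoxy-1,6-epithio-3,4-O-isopropylidene-L-iditol | S1C[C@H](OC(C)=O)[C@H]2OC(C)(C)O[C@@H]2[C@@H](OC(C)=O)C1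
F2 | step 6 | 5-O-acetyl-3,4-O-isopropylidene-6-thio-L-idoseptanose 1,2-(methyl orthoacetate) | S1C[C@H](OC(C)=O)[C@H]2OC(C)(C)O[C@@H]2[C@H]3O[C@](C)(OC)O[C@@H]13
F3 | step 6 | 3,4-O-isopropylidene-6-thio-L-idoseptanose 1,2-(methyl orthoacetate) | S1C[C@H](O)[C@H]2OC(C)(C)O[C@@H]2[C@H]3O[C@](C)(OC)O[C@@H]13
F4 | step 6 | 3,4-O-isopropylidene-5-O-(methoxymethyl)-6-thio-L-idoseptanose 1,2-(methyl orthoacetate) | S1C[C@H](OCOC)[C@H]2OC(C)(C)O[C@@H]2[C@H]3O[C@](C)(OC)O[C@@H]13
F5 | step 6 | S,S-dioxide of F4 | O=S1(=O)C[C@H](OCOC)[C@H]2OC(C)(C)O[C@@H]2[C@H]3O[C@](C)(OC)O[C@@H]13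
F6 | step 6 | orthoester-bridged enol ether (analogue of 13 with O–C(Me)(OMe)–O in place of O–CH2–O) | C1=C3O[C@@](C)(OC)O[C@@H]3[C@H]2OC(C)(C)O[C@@H]2[C@H]1OCOC
F7 | step 6 | (5S,6R,7S,8R)-8-acetoxy-6,7-(isopropylidenedioxy)-5-(methoxymethoxy)-2-(2-phenylethyl)-5,6,7,8-tetrahydro-4H-chromen-4-one | O=c1cc(CCc2ccccc2)oc2c1[C@H](OCOC)[C@H]1OC(C)(C)O[C@@H]1[C@H]2OC(C)=O
F8 | step 8 | α-chloro sulfone (Cl on the CH2 α-carbon of 10) | O=S1(=O)[C@H](Cl)[C@H](OCOC)[C@H]2OC(C)(C)O[C@@H]2[C@H]3OCO[C@@H]13
F9 | step 15 | 8-O-triflate of 20 | O=c1cc(CCc2ccccc2)oc2c1[C@H](OCOC)[C@H]1OC(C)(C)O[C@@H]1[C@H]2OS(=O)(=O)C(F)(F)F
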